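Megaphone is disconnected at C5–C6 of the cyclohexenone ring (C1 carbonyl, C2=C3, C4 OMe, C5 CH2, C6 quaternary): C6 is the α′ carbon of the C1 ketone and C5 a primary carbon next to the methoxy-bearing C4. The key step closes this ring by intramolecular γ-alkylation of a β-keto sulfoxide dianion; the C2 sulfoxide steers enolisation to C6 and is then lost thermally to unveil the C2=C3 enone in the same operation. The precursor is an acyclic keto sulfoxide carrying the (7S,8R) side chain, the (S)-methoxy carbon and a primary tosylate. Both C6 epimers of the cyclised enone converge in a final α′-allylation that sets the quaternary centre.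

Key step: step 10

Remark: atoms are numbered C1 (C=O), C2=C3, C4 (CH–OMe), C5 (CH2), C6 (quaternary C), C7 (CH–CH3), C8 (CH(OH)–aryl); (2S)-but-3-ene-1,2-diol and the (Z)-crotyl pinacol boronate are taken as purchasable.

Step 1
Reactants: 1 3,4,5-trimethoxybenzaldehyde; 2 2-[(2Z)-but-2-en-1-yl]-4,4,5,5-tetramethyl-1,3,2-dioxaborolane
Product: 4 (1R,2S)-2-methyl-1-(3,4,5-trimethoxyphenyl)but-3-en-1-ol, via pinacol borate ester 3 (not isolated)
Conditions: (R)-3,3′-bis(2,4,6-triisopropylphenyl)-1,1′-binaphthyl-2,2′-diyl hydrogen phosphate (5 mol %), toluene, −30 °C; aqueous NaHCO3 work-up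
Reagents that add atoms: none
Why: Chiral-phosphoric-acid-catalysed crotylboration through a closed chair transition state, in which the Z boronate gives the syn Me/OH relationship and the (R)-acid is expected to direct attack to the Re face of the aldehyde, setting C8 as R and C7 as S.

Step 2
Reactants: 4 (1R,2S)-2-methyl-1-(3,4,5-trimethoxyphenyl)but-3-en-1-ol
Product: 5 tert-butyl(dimethyl){[(1R,2S)-2-methyl-1-(3,4,5-trimethoxyphenyl)but-3-en-1-yl]oxy}silane
Conditions: TBSOTf, 2,6-lutidine, CH2Cl2, 0 °C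
Reagents that add atoms: tert-butyldimethylsilyl trifluoromethanesulfonate, CC(C)(C)[Si](C)(C)OS(=O)(=O)C(F)(F)F
Why: Silylation of the secondary benzylic alcohol with a silyl triflate, which protects C8–OH against the later carbanion steps and touches no stereocentre.

Step 3
Reactants: 5 tert-butyl(dimethyl){[(1R,2S)-2-methyl-1-(3,4,5-trimethoxyphenyl)but-3-en-1-yl]oxy}silane
Product: 7 (3S,4R)-4-{[tert-butyl(dimethyl)silyl]oxy}-3-methyl-4-(3,4,5-trimethoxyphenyl)butan-1-ol, via B-alkyl-9-BBN adduct 6 (not isolated)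
Conditions: 9-BBN, THF, 0 °C to rt; then NaOH, H2O2, H2O, 0 °C
Reagents that add atoms: hydrogen peroxide, OO
Why: Anti-Markovnikov hydroboration–oxidation, in which the bulky borane places boron on the terminal carbon (future C1) and oxidation leaves C7 and C8 untouched.

Step 4
Reactants: 7 (3S,4R)-4-{[tert-butyl(dimethyl)silyl]oxy}-3-methyl-4-(3,4,5-trimethoxyphenyl)butan-1-ol
Product: 8 (3S,4R)-4-{[tert-butyl(dimethyl)silyl]oxy}-3-methyl-4-(3,4,5-trimethoxyphenyl)butanoic acid
Conditions: TEMPO (cat.), PhI(OAc)2, MeCN–H2O, rt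
Reagents that add atoms: water, O
Why: Oxoammonium-mediated oxidation of the primary alcohol through the aldehyde hydrate to the acid, which spares the silyl ether and cannot epimerise C7 because it is β to the new carbonyl.

Step 5
Reactants: 9 (2S)-but-3-ene-1,2-diol
Product: 10 (2S)-2-hydroxybut-3-en-1-yl 4-methylbenzenesulfonate
Conditions: TsCl, Bu2SnO (2 mol %), Et3N, CH2Cl2, 0 °C to rt
Reagents that add atoms: 4-methylbenzenesulfonyl chloride, Cc1ccc(cc1)S(=O)(=O)Cl
Why: Tin-acetal-mediated regioselective sulfonylation, in which the stannylene acetal of the 1,2-diol reacts only at the primary oxygen (future C5).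

Step 6
Reactants: 10 (2S)-2-hydroxybut-3-en-1-yl 4-methylbenzenesulfonate
Product: 11 (2S)-2-methoxybut-3-en-1-yl 4-methylbenzenesulfonate
Conditions: Me3OBF4, 1,8-bis(dimethylamino)naphthalene, CH2Cl2, rt
Reagents that add atoms: trimethyloxonium tetrafluoroborate, C[O+](C)C.F[B-](F)(F)F
Why: O-Methylation with an oxonium salt under non-nucleophilic buffering, so no alkoxide forms and neither epoxide closure onto the tosylate nor loss of the allylic stereocentre (future C4) should occur.

Step 7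
Reactants: 11 (2S)-2-methoxybut-3-en-1-yl 4-methylbenzenesulfonate
Product: 12 (2S)-2-methoxy-4-(phenylsulfanyl)butyl 4-methylbenzenesulfonate
Conditions: PhSH, AIBN (cat.), toluene, 80 °C
Reagents that add atoms: thiophenol, Sc1ccccc1
Why: Radical thiol–ene hydrothiolation, in which the thiyl radical adds to the terminal alkene carbon (future C2) and the stereocentre is not part of the radical chain.

Step 8
Reactants: 12 (2S)-2-methoxy-4-(phenylsulfanyl)butyl 4-methylbenzenesulfonate
Product: 13 (2S)-2-methoxy-4-(phenylsulfinyl)butyl 4-methylbenzenesulfonate (both configurations at sulfur)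
Conditions: NaIO4, MeOH–H2O, 0 °C
Reagents that add atoms: sodium periodate, [Na+].[O-]I(=O)(=O)=O
Why: Chemoselective sulfide-to-sulfoxide oxidation with one equivalent of periodate, which stops before the sulfone; the sulfur configuration is irrelevant because sulfur is removed in step 10.

Step 9
Reactants: 8 (3S,4R)-4-{[tert-butyl(dimethyl)silyl]oxy}-3-methyl-4-(3,4,5-trimethoxyphenyl)butanoic acid; 13 (2S)-2-methoxy-4-(phenylsulfinyl)butyl 4-methylbenzenesulfonate
Product: 15 (2S,7S,8R)-8-{[tert-butyl(dimethyl)silyl]oxy}-2-methoxy-7-methyl-5-oxo-4-(phenylsulfinyl)-8-(3,4,5-trimethoxyphenyl)octyl 4-methylbenzenesulfonate (mixture at C4 of the chain and at sulfur), via acyl imidazole 14 (not isolated)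
Conditions: 8, 1,1′-carbonyldiimidazole, THF, rt; added to 13 (2.1 equiv) and LiN(i-Pr)2 (2.1 equiv), THF, −78 °C; AcOH quench at −78 °C
Reagents that add atoms: none
Why: Claisen-type acylation of an α-sulfinyl carbanion by an acyl imidazole forms the C1–C2 bond, the second equivalent of carbanion deprotonating the more acidic product, and the new C2 and sulfur centres are inconsequential mixtures.

Step 10
Reactants: 15 (2S,7S,8R)-8-{[tert-butyl(dimethyl)silyl]oxy}-2-methoxy-7-methyl-5-oxo-4-(phenylsulfinyl)-8-(3,4,5-trimethoxyphenyl)octyl 4-methylbenzenesulfonate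
Product: 17 (4R)-6-[(1R,2S)-1-{[tert-butyl(dimethyl)silyl]oxy}-1-(3,4,5-trimethoxyphenyl)propan-2-yl]-4-methoxycyclohex-2-en-1-one (both C6 epimers), via cyclised α-sulfinyl ketone 16 (not isolated)
Conditions: LiN(i-Pr)2 (2.2 equiv), THF, −78 to 0 °C; AcOH, −78 °C; then toluene, 80 °C
Reagents that add atoms: none
Why: Two equivalents of base remove first the C2–H (between C=O and S=O) and then a C6–H, the more basic γ-carbon C6 of this dianion displaces the tosylate at C5 by SN2, and the neutralised α-sulfinyl ketone then loses benzenesulfenic acid by thermal syn-elimination toward C3. The closest known reaction type is the γ-alkylation of β-keto sulfoxide (and β-keto ester) dianions followed by sulfoxide pyrolysis to an enone, here run intramolecularly. The six-membered ring closes in the 6-(enolendo)-exo-tet mode, with the C6=C1 enolate bond inside the new ring and the leaving group outside it. C6 is formed without control and C2 and sulfur are mixtures, but C2 and sulfur are erased by the elimination and C6 by enolisation in step 11, so all isomers converge, while C4, C7 and C8 are not touched. The step needs C6-alkylation over C2- and O-alkylation, secured because the C2 charge is sulfinyl-stabilised and could only close a four-membered ring whereas the non-stabilised C6 site is the most nucleophilic atom, and it needs ring closure before elimination, secured by keeping the substrate at or below 0 °C until it has cyclised.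

Step 11
Reactants: 17 (4R)-6-[(1R,2S)-1-{[tert-butyl(dimethyl)silyl]oxy}-1-(3,4,5-trimethoxyphenyl)propan-2-yl]-4-methoxycyclohex-2-en-1-one
Product: 18 (4R,6R)-6-[(1R,2S)-1-{[tert-butyl(dimethyl)silyl]oxy}-1-(3,4,5-trimethoxyphenyl)propan-2-yl]-4-methoxy-6-(prop-2-en-1-yl)cyclohex-2-en-1-one
Conditions: LiN(i-Pr)2, THF, −78 °C; allyl bromide, DMPU, −78 to −30 °C
Reagents that add atoms: allyl bromide, C=CCBr
Why: Kinetic α′-alkylation of a cross-conjugated enone enolate (C6–H is the only α′-hydrogen), in which the allyl halide should enter on the ring face trans to the C4 methoxy group, which is also the face left open by the side chain in its allylic-strain-minimised rotamer (C7–H eclipsing the enolate, the aryl(silyloxy)methyl group shielding the other face), giving 6R from both epimers of 17.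

Step 12
Reactants: 18 (4R,6R)-6-[(1R,2S)-1-{[tert-butyl(dimethyl)silyl]oxy}-1-(3,4,5-trimethoxyphenyl)propan-2-yl]-4-methoxy-6-(prop-2-en-1-yl)cyclohex-2-en-1-one
Product: 19 megaphone, (4R,6R)-6-[(1R,2S)-1-hydroxy-1-(3,4,5-trimethoxyphenyl)propan-2-yl]-4-methoxy-6-(prop-2-en-1-yl)cyclohex-2-en-1-one
Conditions: Bu4NF, AcOH, THF, 0 °C to rt
Reagents that add atoms: none
Why: Fluoride-mediated desilylation, buffered with acetic acid so that the γ-methoxy enone is not exposed to strong base, frees C8–OH without affecting any stereocentre.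

Compound list
1 | 3,4,5-trimethoxybenzaldehyde | COc1cc(C=O)cc(OC)c1OC | starting material
2 | 2-[(2Z)-but-2-en-1-yl]-4,4,5,5-tetramethyl-1,3,2-dioxaborolane | C/C=C\CB1OC(C)(C)C(C)(C)O1 | starting material
3 | 2-{[(1R,2S)-2-methyl-1-(3,4,5-trimethoxyphenyl)but-3-en-1-yl]oxy}-4,4,5,5-tetramethyl-1,3,2-dioxaborolane | C=C[C@H](C)[C@@H](OB1OC(C)(C)C(C)(C)O1)c1cc(OC)c(OC)c(OC)c1 | intermediate (not isolated)
4 | (1R,2S)-2-methyl-1-(3,4,5-trimethoxyphenyl)but-3-en-1-ol | C=C[C@H](C)[C@@H](O)c1cc(OC)c(OC)c(OC)c1 | intermediate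
5 | tert-butyl(dimethyl){[(1R,2S)-2-methyl-1-(3,4,5-trimethoxyphenyl)but-3-en-1-yl]oxy}silane | C=C[C@H](C)[C@@H](O[Si](C)(C)C(C)(C)C)c1cc(OC)c(OC)c(OC)c1 | intermediate
6 | 9-[(3S,4R)-4-{[tert-butyl(dimethyl)silyl]oxy}-3-methyl-4-(3,4,5-trimethoxyphenyl)butyl]-9-borabicyclo[3.3.1]nonane | B1(C2CCCC1CCC2)CC[C@H](C)[C@@H](O[Si](C)(C)C(C)(C)C)c1cc(OC)c(OC)c(OC)c1 | intermediate (not isolated)
7 | (3S,4R)-4-{[tert-butyl(dimethyl)silyl]oxy}-3-methyl-4-(3,4,5-trimethoxyphenyl)butan-1-ol | OCC[C@H](C)[C@@H](O[Si](C)(C)C(C)(C)C)c1cc(OC)c(OC)c(OC)c1 | intermediate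
8 | (3S,4R)-4-{[tert-butyl(dimethyl)silyl]oxy}-3-methyl-4-(3,4,5-trimethoxyphenyl)butanoic acid | OC(=O)C[C@H](C)[C@@H](O[Si](C)(C)C(C)(C)C)c1cc(OC)c(OC)c(OC)c1 | intermediate
9 | (2S)-but-3-ene-1,2-diol | OC[C@@H](O)C=C | starting material
10 | (2S)-2-hydroxybut-3-en-1-yl 4-methylbenzenesulfonate | Cc1ccc(cc1)S(=O)(=O)OC[C@@H](O)C=C | intermediate
11 | (2S)-2-methoxybut-3-en-1-yl 4-methylbenzenesulfonate | Cc1ccc(cc1)S(=O)(=O)OC[C@@H](OC)C=C | intermediate
12 | (2S)-2-methoxy-4-(phenylsulfanyl)butyl 4-methylbenzenesulfonate | Cc1ccc(cc1)S(=O)(=O)OC[C@@H](OC)CCSc1ccccc1 | intermediate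
13 | (2S)-2-methoxy-4-(phenylsulfinyl)butyl 4-methylbenzenesulfonate | Cc1ccc(cc1)S(=O)(=O)OC[C@@H](OC)CCS(=O)c1ccccc1 | intermediate
14 | 1-[(3S,4R)-4-{[tert-butyl(dimethyl)silyl]oxy}-3-methyl-4-(3,4,5-trimethoxyphenyl)butanoyl]-1H-imidazole | O=C(C[C@H](C)[C@@H](O[Si](C)(C)C(C)(C)C)c1cc(OC)c(OC)c(OC)c1)n1ccnc1 | intermediate (not isolated)
15 | (2S,7S,8R)-8-{[tert-butyl(dimethyl)silyl]oxy}-2-methoxy-7-methyl-5-oxo-4-(phenylsulfinyl)-8-(3,4,5-trimethoxyphenyl)octyl 4-methylbenzenesulfonate | Cc1ccc(cc1)S(=O)(=O)OC[C@@H](OC)CC(S(=O)c1ccccc1)C(=O)C[C@H](C)[C@@H](O[Si](C)(C)C(C)(C)C)c1cc(OC)c(OC)c(OC)c1 | intermediate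
16 | (4R)-6-[(1R,2S)-1-{[tert-butyl(dimethyl)silyl]oxy}-1-(3,4,5-trimethoxyphenyl)propan-2-yl]-4-methoxy-2-(phenylsulfinyl)cyclohexan-1-one | O=C1C(S(=O)c2ccccc2)C[C@H](OC)CC1[C@H](C)[C@@H](O[Si](C)(C)C(C)(C)C)c1cc(OC)c(OC)c(OC)c1 | intermediate (not isolated)
17 | (4R)-6-[(1R,2S)-1-{[tert-butyl(dimethyl)silyl]oxy}-1-(3,4,5-trimethoxyphenyl)propan-2-yl]-4-methoxycyclohex-2-en-1-one | O=C1C=C[C@H](OC)CC1[C@H](C)[C@@H](O[Si](C)(C)C(C)(C)C)c1cc(OC)c(OC)c(OC)c1 | intermediate
18 | (4R,6R)-6-[(1R,2S)-1-{[tert-butyl(dimethyl)silyl]oxy}-1-(3,4,5-trimethoxyphenyl)propan-2-yl]-4-methoxy-6-(prop-2-en-1-yl)cyclohex-2-en-1-one | C=CC[C@]1([C@H](C)[C@@H](O[Si](C)(C)C(C)(C)C)c2cc(OC)c(OC)c(OC)c2)C[C@@H](OC)C=CC1=O | intermediate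
19 | megaphone, (4R,6R)-6-[(1R,2S)-1-hydroxy-1-(3,4,5-trimethoxyphenyl)propan-2-yl]-4-methoxy-6-(prop-2-en-1-yl)cyclohex-2-en-1-one | C=CC[C@]1([C@H](C)[C@@H](O)c2cc(OC)c(OC)c(OC)c2)C[C@@H](OC)C=CC1=O | target

Total steps: 12. Longest linear sequence: 8 steps (steps 1–4, then 9–12; the branch 5–8, then 9–12, is equally long).

Steps most likely to fail

Step 10. The acyclic keto sulfoxide may lose sulfenic acid thermally before the ring has closed, or the monoanion may O-alkylate if the second deprotonation is incomplete. The fallback replaces the labile sulfoxide by a sulfone and separates ring closure from enone formation. It sets out from sulfide 12, which is oxidised with mCPBA (2.2 equiv) to the sulfone F1. Lithiation of F1 with LiN(i-Pr)2 and acylation with acyl imidazole 14 gives the thermally robust β-keto sulfone F2. Its dianion (LiN(i-Pr)2, 2.2 equiv, THF, −78 to 25 °C) closes the same C5–C6 bond to give the 2-(phenylsulfonyl)cyclohexanone F3. Reductive desulfonylation with SmI2 in THF–MeOH gives the saturated ketone F4. Kinetic enolisation at C2 (LiN(i-Pr)2, Me3SiCl, −78 °C) gives the trimethylsilyl enol ether F5, and Saegusa–Ito oxidation with Pd(OAc)2 in MeCN returns to enone 17.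

Step 11. The hindered α′-methine may be deprotonated slowly, so that γ-deprotonation at C4 competes, which would lead to allylation at C2 and erosion of the C4 centre. The fallback allylates before the enone exists, through a second dianion in which C2 is blocked. It sets out from 15, which is cyclised as in step 10 but worked up cold so that the sulfinyl ketone 16 is isolated. Treatment of 16 with LiN(i-Pr)2 (2.2 equiv) and then allyl bromide (1.0 equiv) at −78 °C should allylate only the γ-carbon C6, with the same facial bias, to give the allylated sulfinyl ketone F6. Heating F6 in toluene at 80 °C eliminates benzenesulfenic acid and returns to 18.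

Step 9. The basic sulfinyl carbanion may enolise the acyl imidazole instead of attacking it, and on standing it may displace its own tosylate. The fallback changes the acylation into an addition to a non-enolisable-on-this-timescale aldehyde followed by oxidation. It sets out from alcohol 7, which is converted by Dess–Martin oxidation into the aldehyde F7. Addition of lithiated 13 (1.1 equiv, THF, −78 °C, short contact time) gives the β-hydroxy sulfoxide F8, and a second Dess–Martin oxidation returns to 15.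

Further compounds
F1 | step 10 | (2S)-2-methoxy-4-(phenylsulfonyl)butyl 4-methylbenzenesulfonate | Cc1ccc(cc1)S(=O)(=O)OC[C@@H](OC)CCS(=O)(=O)c1ccccc1
F2 | step 10 | (2S,7S,8R)-8-{[tert-butyl(dimethyl)silyl]oxy}-2-methoxy-7-methyl-5-oxo-4-(phenylsulfonyl)-8-(3,4,5-trimethoxyphenyl)octyl 4-methylbenzenesulfonate | Cc1ccc(cc1)S(=O)(=O)OC[C@@H](OC)CC(S(=O)(=O)c1ccccc1)C(=O)C[C@H](C)[C@@H](O[Si](C)(C)C(C)(C)C)c1cc(OC)c(OC)c(OC)c1
F3 | step 10 | (4R)-6-[(1R,2S)-1-{[tert-butyl(dimethyl)silyl]oxy}-1-(3,4,5-trimethoxyphenyl)propan-2-yl]-4-methoxy-2-(phenylsulfonyl)cyclohexan-1-one | O=C1C(S(=O)(=O)c2ccccc2)C[C@H](OC)CC1[C@H](C)[C@@H](O[Si](C)(C)C(C)(C)C)c1cc(OC)c(OC)c(OC)c1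
F4 | step 10 | (4S)-2-[(1R,2S)-1-{[tert-butyl(dimethyl)silyl]oxy}-1-(3,4,5-trimethoxyphenyl)propan-2-yl]-4-methoxycyclohexan-1-one | O=C1CC[C@H](OC)CC1[C@H](C)[C@@H](O[Si](C)(C)C(C)(C)C)c1cc(OC)c(OC)c(OC)c1
F5 | step 10 | {[(4S)-6-[(1R,2S)-1-{[tert-butyl(dimethyl)silyl]oxy}-1-(3,4,5-trimethoxyphenyl)propan-2-yl]-4-methoxycyclohex-1-en-1-yl]oxy}trimethylsilane | C[Si](C)(C)OC1=CC[C@H](OC)CC1[C@H](C)[C@@H](O[Si](C)(C)C(C)(C)C)c1cc(OC)c(OC)c(OC)c1
F6 | step 11 | (4R,6R)-6-[(1R,2S)-1-{[tert-butyl(dimethyl)silyl]oxy}-1-(3,4,5-trimethoxyphenyl)propan-2-yl]-4-methoxy-2-(phenylsulfinyl)-6-(prop-2-en-1-yl)cyclohexan-1-one | C=CC[C@]1([C@H](C)[C@@H](O[Si](C)(C)C(C)(C)C)c2cc(OC)c(OC)c(OC)c2)C[C@@H](OC)CC(S(=O)c2ccccc2)C1=O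
F7 | step 9 | (3S,4R)-4-{[tert-butyl(dimethyl)silyl]oxy}-3-methyl-4-(3,4,5-trimethoxyphenyl)butanal | O=CC[C@H](C)[C@@H](O[Si](C)(C)C(C)(C)C)c1cc(OC)c(OC)c(OC)c1
F8 | step 9 | (2S,7S,8R)-8-{[tert-butyl(dimethyl)silyl]oxy}-5-hydroxy-2-methoxy-7-methyl-4-(phenylsulfinyl)-8-(3,4,5-trimethoxyphenyl)octyl 4-methylbenzenesulfonate | Cc1ccc(cc1)S(=O)(=O)OC[C@@H](OC)CC(S(=O)c1ccccc1)C(O)C[C@H](C)[C@@H](O[Si](C)(C)C(C)(C)C)c1cc(OC)c(OC)c(OC)c1
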